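**Plan**
- **Cuts.** The free ring-bound CO2H is traced back to a benzyl ester, and the lactone C=O to an aldehyde-level carbon. The main cut lies between the last CH2 of the decamethylene chain and the CH that bears the free side-chain CO2H. It gives unprotected dec-9-enyl (R)-malate and an α-iodo derivative of an (S)-homocitrate core. The core is cut at CH2–C(quaternary) (aldol) and at the keto carbon–CH2 bond of the arm (oxalate plus Grignard reagent). The malate is cut at its alkyl ester C–O bond.
- **Enabling feature.** The oxygen on the fully substituted ring carbon is β to the side-chain carboxyl carbon and is also bound to the lactone carbonyl carbon. With that carbon held at the aldehyde level, the O, CHO and CO2H groups knit into a 2,8-dioxabicyclo[3.2.1]octan-3-one (an oxolane ring bridged over a 1,3-dioxan-4-one ring). This cage is absent from the target. In it the future CH is the only carbon that can be activated, and it has one open face.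
- **Forward order.** Keto ester, then aldol, then ozonolysis (the oxolane ring closes as a lactol), then silver-promoted acylation (the dioxanone ring closes), then iodination, then radical union with the whole malate chain. The cage is then opened and oxidised to the γ-lactone, and hydrogenolysis finishes the route.
- **Stereochemistry.** The quaternary S centre comes from the Cu(OTf)2/(S,S)-tBu-box aldol. The adjacent S CH comes from exo-face radical addition on the cage. The R carbinol of the malate comes from D-malic acid.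

Key step: step 8

Assumption: keto ester 3 is taken to chelate the copper catalyst as pyruvate esters do, so the (S,S)-ligand should give the S carbinol; if the sense were opposite, the (R,R)-ligand would be used.

**Step 1**
Reactants: 1 dibenzyl oxalate; 2 but-3-en-1-ylmagnesium bromide
Product: 3 benzyl 2-oxohex-5-enoate
Conditions: 2 (1.0 equiv, THF) added to 1 (1.3 equiv), THF, −78 °C; 1 M HCl quench
Reagents that add atoms: none
Why: Mono-addition of a Grignard reagent to a dialkyl oxalate stops at the α-keto ester because the magnesium hemiketal alkoxide persists at −78 °C until the quench; no stereocentre is formed.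

**Step 2**
Reactants: 4 S-tert-butyl ethanethioate
Product: 6 1-(tert-butylsulfanyl)-1-(trimethylsilyloxy)ethene, via lithium thioester enolate 5 (not isolated)
Conditions: LiN(iPr)2, THF, −78 °C; Me3SiCl, −78 °C to rt; distillation
Reagents that add atoms: chlorotrimethylsilane C[Si](C)(C)Cl
Why: Kinetic enolisation of a thioester followed by O-silylation is the standard silyl ketene thioacetal synthesis; no stereocentre is formed.

**Step 3**
Reactants: 3 benzyl 2-oxohex-5-enoate; 6 1-(tert-butylsulfanyl)-1-(trimethylsilyloxy)ethene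
Product: 8 benzyl (2S)-2-[2-(tert-butylsulfanyl)-2-oxoethyl]-2-hydroxyhex-5-enoate, via silyl ether 7 (not isolated)
Conditions: Cu(OTf)2 (10 mol%), 2,2'-(propane-2,2-diyl)bis[(4S)-4-tert-butyl-4,5-dihydrooxazole] (11 mol%), THF, −78 °C; then 1 M HCl, THF, rt
Reagents that add atoms: none
Why: In this catalytic enantioselective Mukaiyama aldol addition to an α-keto ester, 3 binds divalent copper through both carbonyl oxygens in a square-planar chelate whose tert-butyl groups leave only the si face of the ketone open, which should set the fully substituted carbinol carbon as S.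

**Step 4**
Reactants: 8 benzyl (2S)-2-[2-(tert-butylsulfanyl)-2-oxoethyl]-2-hydroxyhex-5-enoate
Product: 10 benzyl (2S)-2-[2-(tert-butylsulfanyl)-2-oxoethyl]-5-hydroxyoxolane-2-carboxylate (both anomers), via hydroxy aldehyde 9 (not isolated)
Conditions: O3, CH2Cl2, −78 °C; Me2S, −78 °C to rt
Reagents that add atoms: ozone [O-][O+]=O
Why: Ozonolysis with reductive work-up cleaves only the terminal alkene (thioester and benzyl ester are inert at −78 °C), and the γ-hydroxy aldehyde closes spontaneously to the five-membered lactol, whose anomeric centre is of no consequence.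

**Step 5**
Reactants: 10 benzyl (2S)-2-[2-(tert-butylsulfanyl)-2-oxoethyl]-5-hydroxyoxolane-2-carboxylate
Product: 11 benzyl (1S,5S)-3-oxo-2,8-dioxabicyclo[3.2.1]octane-5-carboxylate
Conditions: AgO2CCF3 (1.2 equiv), 2,6-di-tert-butyl-4-methylpyridine (1.3 equiv), 4 Å MS, CH2Cl2 (0.01 M), rt, dark
Reagents that add atoms: none
Why: In this thiophilic-metal-promoted lactonisation of an S-tert-butyl thioester, monovalent silver binds sulfur and the acyl carbon is taken by the lactol OH of the anomer cis to the side chain, while the anomers equilibrate through 9; the acetal centre can only become 1S because the new bridge must span one face of the oxolane ring.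

**Step 6**
Reactants: 11 benzyl (1S,5S)-3-oxo-2,8-dioxabicyclo[3.2.1]octane-5-carboxylate
Product: 13 benzyl (1S,4S,5R)-4-iodo-3-oxo-2,8-dioxabicyclo[3.2.1]octane-5-carboxylate, via lithium enolate 12 (not isolated)
Conditions: LiN(SiMe3)2 (1.05 equiv), THF, −78 °C; cannulated into I2 (1.1 equiv), THF, −78 °C
Reagents that add atoms: iodine II
Why: In this electrophilic α-iodination of a 1,3-dioxan-4-one lithium enolate, C4 is the only α-CH2 in 11 and the ring-held C5–O8 bond overlaps poorly with the enolate, so β-loss should be slow at −78 °C; iodine is expected on the exo face (the C5 descriptor changes only through ranking), and this centre is erased in step 8.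

**Step 7**
Reactants: 14 (R)-malic acid (D-malic acid); 15 dec-9-en-1-ol
Product: 18 (3R)-4-(dec-9-en-1-yloxy)-3-hydroxy-4-oxobutanoic acid, via O-trifluoroacetyl malic anhydride 16 (not isolated), via O-trifluoroacetyl half ester 17 (not isolated)
Conditions: (CF3CO)2O, 0 °C to rt, then evaporation; 15 (1.0 equiv), CH2Cl2, rt; MeOH, rt, evaporation
Reagents that add atoms: none
Why: In this regioselective anhydride alcoholysis, the O-trifluoroacetyl cyclic anhydride is opened by alcohols at the carbonyl next to the electron-poor acyloxy-bearing carbon, and methanol then strips the labile trifluoroacetate; the R centre is not touched.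

**Step 8**
Reactants: 13 benzyl (1S,4S,5R)-4-iodo-3-oxo-2,8-dioxabicyclo[3.2.1]octane-5-carboxylate; 18 (3R)-4-(dec-9-en-1-yloxy)-3-hydroxy-4-oxobutanoic acid
Product: 20 (3R)-4-({10-[(1S,4S,5S)-5-(benzyloxycarbonyl)-3-oxo-2,8-dioxabicyclo[3.2.1]octan-4-yl]decyl}oxy)-3-hydroxy-4-oxobutanoic acid, via secondary iodide 19 (not isolated)
Conditions: 18 (1.5 equiv), Et3B (0.3 equiv, in portions), air, CH2Cl2 (0.5 M), 0 °C to rt; then (Me3Si)3SiH (1.3 equiv), Et3B (0.2 equiv), air, rt
Reagents that add atoms: none
Why: Ethyl radicals from Et3B and O2 abstract iodine from 13 to give the planar, electrophilic C4 lactone radical, which adds to the unsubstituted terminus of the electron-rich alkene of 18; the resulting secondary alkyl radical takes iodine from another molecule of 13 and carries the chain to 19, whose C–I bond is then reduced in the same flask by a (Me3Si)3SiH chain. The closest known reaction type is the Et3B-initiated iodine-atom-transfer (Kharasch-type) addition of α-iodo esters and α-iodo lactones to 1-alkenes, followed by silane deiodination. No ring is closed. The one lasting new stereocentre, C4 of the cage (the α-carbon of the later free acid), is controlled by the temporary bicycle: the C6–C7 ethano bridge covers the endo face, so the alkene should bond on the exo face beside the one-atom O8 bridge and trans to C6, which with 5S gives 4S, while the iodine-bearing carbon of 19 is a mixture that the reduction erases. The step needs site selectivity (only C4 bears iodine, and the arm carbonyl that would offer a second α-position is masked as acetal carbon C1), regioselectivity at the alkene (polarity and sterics both point to the CH2 terminus), and tolerance of the free OH, the free CO2H and the esters. Because no base is present, neither β-loss of O8 from C5, nor epimerisation of the axial C4 substituent, nor enolisation of the malate can occur.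

**Step 9**
Reactants: 20 (3R)-4-({10-[(1S,4S,5S)-5-(benzyloxycarbonyl)-3-oxo-2,8-dioxabicyclo[3.2.1]octan-4-yl]decyl}oxy)-3-hydroxy-4-oxobutanoic acid
Product: 22 (2S)-2-[(2S)-2-(benzyloxycarbonyl)-5-oxooxolan-2-yl]-12-{[(2R)-3-carboxy-2-hydroxypropanoyl]oxy}dodecanoic acid, via lactol diacid 21 (not isolated)
Conditions: CF3CO2H (cat.), THF/H2O (4:1), rt, then concentration; TEMPO (0.2 equiv), PhI(OAc)2 (1.2 equiv), CH2Cl2/H2O, rt
Reagents that add atoms: water O
Why: Mild acid hydrolysis opens the strained acylal well before any alkyl ester, and oxoammonium (TEMPO) oxidation turns the lactol into the γ-lactone much faster than it attacks the deactivated secondary α-hydroxy ester; no stereocentre is touched.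

**Step 10**
Reactants: 22 (2S)-2-[(2S)-2-(benzyloxycarbonyl)-5-oxooxolan-2-yl]-12-{[(2R)-3-carboxy-2-hydroxypropanoyl]oxy}dodecanoic acid
Product: 23 (2S)-2-[(1S)-1-carboxy-11-{[(2R)-3-carboxy-2-hydroxypropanoyl]oxy}undecyl]-5-oxooxolane-2-carboxylic acid (target)
Conditions: H2 (1 atm), Pd/C (10 wt%), EtOAc, rt
Reagents that add atoms: none
Why: Neutral catalytic hydrogenolysis removes the single benzyl ester and leaves the lactone, the primary alkyl malate ester and all three stereocentres untouched.

**Compound list**
1 | dibenzyl oxalate | O=C(OCc1ccccc1)C(=O)OCc1ccccc1 | starting material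
2 | but-3-en-1-ylmagnesium bromide | C=CCC[Mg]Br | starting material
3 | benzyl 2-oxohex-5-enoate | C=CCCC(=O)C(=O)OCc1ccccc1 | intermediate
4 | S-tert-butyl ethanethioate | CC(=O)SC(C)(C)C | starting material
5 | lithium enolate of 4 | [Li+].C=C([O-])SC(C)(C)C | intermediate
6 | 1-(tert-butylsulfanyl)-1-(trimethylsilyloxy)ethene | C=C(O[Si](C)(C)C)SC(C)(C)C | intermediate
7 | benzyl (2S)-2-[2-(tert-butylsulfanyl)-2-oxoethyl]-2-(trimethylsilyloxy)hex-5-enoate | C=CCC[C@](O[Si](C)(C)C)(CC(=O)SC(C)(C)C)C(=O)OCc1ccccc1 | intermediate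
8 | benzyl (2S)-2-[2-(tert-butylsulfanyl)-2-oxoethyl]-2-hydroxyhex-5-enoate | C=CCC[C@](O)(CC(=O)SC(C)(C)C)C(=O)OCc1ccccc1 | intermediate
9 | benzyl (2S)-2-[2-(tert-butylsulfanyl)-2-oxoethyl]-2-hydroxy-5-oxopentanoate | O=CCC[C@](O)(CC(=O)SC(C)(C)C)C(=O)OCc1ccccc1 | intermediate
10 | benzyl (2S)-2-[2-(tert-butylsulfanyl)-2-oxoethyl]-5-hydroxyoxolane-2-carboxylate (both anomers) | CC(C)(C)SC(=O)C[C@]1(C(=O)OCc2ccccc2)CCC(O)O1 | intermediate
11 | benzyl (1S,5S)-3-oxo-2,8-dioxabicyclo[3.2.1]octane-5-carboxylate | O=C1C[C@]2(C(=O)OCc3ccccc3)CC[C@H](O1)O2 | intermediate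
12 | lithium enolate of 11 | [Li+].[O-]C1=C[C@]2(C(=O)OCc3ccccc3)CC[C@H](O1)O2 | intermediate
13 | benzyl (1S,4S,5R)-4-iodo-3-oxo-2,8-dioxabicyclo[3.2.1]octane-5-carboxylate (exo iodide) | O=C1[C@@H](I)[C@]2(C(=O)OCc3ccccc3)CC[C@H](O1)O2 | intermediate
14 | (R)-malic acid | O=C(O)C[C@@H](O)C(=O)O | starting material
15 | dec-9-en-1-ol | C=CCCCCCCCCO | starting material
16 | (3R)-2,5-dioxooxolan-3-yl trifluoroacetate | O=C1C[C@@H](OC(=O)C(F)(F)F)C(=O)O1 | intermediate
17 | (3R)-4-(dec-9-en-1-yloxy)-4-oxo-3-(trifluoroacetoxy)butanoic acid | O=C(O)C[C@@H](OC(=O)C(F)(F)F)C(=O)OCCCCCCCCC=C | intermediate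
18 | (3R)-4-(dec-9-en-1-yloxy)-3-hydroxy-4-oxobutanoic acid | O=C(O)C[C@@H](O)C(=O)OCCCCCCCCC=C | intermediate
19 | (3R)-4-({10-[(1S,4S,5S)-5-(benzyloxycarbonyl)-3-oxo-2,8-dioxabicyclo[3.2.1]octan-4-yl]-9-iododecyl}oxy)-3-hydroxy-4-oxobutanoic acid (both epimers at the C–I carbon) | O=C1[C@@H](CC(I)CCCCCCCCOC(=O)[C@H](O)CC(=O)O)[C@]2(C(=O)OCc3ccccc3)CC[C@H](O1)O2 | intermediate
20 | (3R)-4-({10-[(1S,4S,5S)-5-(benzyloxycarbonyl)-3-oxo-2,8-dioxabicyclo[3.2.1]octan-4-yl]decyl}oxy)-3-hydroxy-4-oxobutanoic acid | O=C1[C@@H](CCCCCCCCCCOC(=O)[C@H](O)CC(=O)O)[C@]2(C(=O)OCc3ccccc3)CC[C@H](O1)O2 | intermediate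
21 | (2S)-2-[(2S)-2-(benzyloxycarbonyl)-5-hydroxyoxolan-2-yl]-12-{[(2R)-3-carboxy-2-hydroxypropanoyl]oxy}dodecanoic acid (both anomers) | O=C(O)C[C@@H](O)C(=O)OCCCCCCCCCC[C@H](C(=O)O)[C@]1(C(=O)OCc2ccccc2)CCC(O)O1 | intermediate
22 | (2S)-2-[(2S)-2-(benzyloxycarbonyl)-5-oxooxolan-2-yl]-12-{[(2R)-3-carboxy-2-hydroxypropanoyl]oxy}dodecanoic acid | O=C(O)C[C@@H](O)C(=O)OCCCCCCCCCC[C@H](C(=O)O)[C@]1(C(=O)OCc2ccccc2)CCC(=O)O1 | intermediate
23 | (2S)-2-[(1S)-1-carboxy-11-{[(2R)-3-carboxy-2-hydroxypropanoyl]oxy}undecyl]-5-oxooxolane-2-carboxylic acid | O=C(O)C[C@@H](O)C(=O)OCCCCCCCCCC[C@H](C(=O)O)[C@]1(C(=O)O)CCC(=O)O1 | target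

**Total step count:** 10.
**Longest linear sequence:** 8 (steps 1, 3, 4, 5, 6, 8, 9, 10).

**Steps most likely to fail**

**1. Step 8.**
- What may go wrong: the hindered C4 radical may add too slowly to the unactivated alkene, so the iodine-transfer chain breaks down and 13 is consumed by simple reduction.
- The fallback sets out from 13 and 14 and returns at 20.
- Keck radical allylation of 13 with Bu3SnCH2CH=CH2 (AIBN, benzene, 80 °C) uses a much faster trap that fragments irreversibly. On the same exo face it should give benzyl (1S,4S,5S)-3-oxo-4-(prop-2-en-1-yl)-2,8-dioxabicyclo[3.2.1]octane-5-carboxylate F1.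
- Anhydride 16, made from 14 as in step 7, is opened with non-8-en-1-ol to (3R)-4-(non-8-en-1-yloxy)-4-oxo-3-(trifluoroacetoxy)butanoic acid F2. Methanol then gives (3R)-3-hydroxy-4-(non-8-en-1-yloxy)-4-oxobutanoic acid F3.
- Cross metathesis of F1 with an excess of F3 (second-generation Grubbs catalyst, CH2Cl2, 40 °C) should give (3R)-4-({(8E)-10-[(1S,4S,5S)-5-(benzyloxycarbonyl)-3-oxo-2,8-dioxabicyclo[3.2.1]octan-4-yl]dec-8-en-1-yl}oxy)-3-hydroxy-4-oxobutanoic acid F4.
- Hydrogenation of the alkene over RhCl(PPh3)3 (H2, benzene/EtOH) leaves the benzyl ester in place and leads to 20.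

**2. Step 5.**
- What may go wrong: intermolecular acyl transfer may compete with ring closure, or the strained acylal may be reopened by the acid released as it forms.
- The fallback sets out from 8 and returns at 11. It closes the other C–O bond of the bridge.
- Thiophilic hydrolysis of the thioester (AgO2CCF3, THF/H2O, rt) spares the benzyl ester and should give (3S)-3-[(benzyloxy)carbonyl]-3-hydroxyhept-6-enoic acid F5.
- Ozonolysis as in step 4 gives [(2S)-2-(benzyloxycarbonyl)-5-hydroxyoxolan-2-yl]acetic acid F6.
- Acid-catalysed dehydration (camphorsulfonic acid cat., benzene, Dean–Stark trap) generates the ring oxocarbenium ion, which the carboxylic acid captures as in classical pseudo-ester formation, giving 11.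

**3. Step 6.**
- What may go wrong: the lithium enolate may fragment (loss of the O8 bridge from C5, or ketene formation by loss of O2), or iodination may proceed twice.
- The fallback sets out from 11 and returns at 13. It never lets a free enolate build up.
- LiN(SiMe3)2 is added to a mixture of 11 and Me3SiCl in THF at −78 °C (internal quench). This should give the neutral ketene acetal benzyl (1S,5S)-3-(trimethylsilyloxy)-2,8-dioxabicyclo[3.2.1]oct-3-ene-5-carboxylate F7.
- N-Iodosuccinimide in CH2Cl2 at −78 °C then converts F7 into 13.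

**Further compounds**
F1 | step 8 | benzyl (1S,4S,5S)-3-oxo-4-(prop-2-en-1-yl)-2,8-dioxabicyclo[3.2.1]octane-5-carboxylate | O=C1[C@@H](CC=C)[C@]2(C(=O)OCc3ccccc3)CC[C@H](O1)O2
F2 | step 8 | (3R)-4-(non-8-en-1-yloxy)-4-oxo-3-(trifluoroacetoxy)butanoic acid | O=C(O)C[C@@H](OC(=O)C(F)(F)F)C(=O)OCCCCCCCC=C
F3 | step 8 | (3R)-3-hydroxy-4-(non-8-en-1-yloxy)-4-oxobutanoic acid | O=C(O)C[C@@H](O)C(=O)OCCCCCCCC=C
F4 | step 8 | (3R)-4-({(8E)-10-[(1S,4S,5S)-5-(benzyloxycarbonyl)-3-oxo-2,8-dioxabicyclo[3.2.1]octan-4-yl]dec-8-en-1-yl}oxy)-3-hydroxy-4-oxobutanoic acid | O=C1[C@@H](C/C=C/CCCCCCCOC(=O)[C@H](O)CC(=O)O)[C@]2(C(=O)OCc3ccccc3)CC[C@H](O1)O2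
F5 | step 5 | (3S)-3-[(benzyloxy)carbonyl]-3-hydroxyhept-6-enoic acid | C=CCC[C@](O)(CC(=O)O)C(=O)OCc1ccccc1
F6 | step 5 | [(2S)-2-(benzyloxycarbonyl)-5-hydroxyoxolan-2-yl]acetic acid | O=C(O)C[C@]1(C(=O)OCc2ccccc2)CCC(O)O1
F7 | step 6 | benzyl (1S,5S)-3-(trimethylsilyloxy)-2,8-dioxabicyclo[3.2.1]oct-3-ene-5-carboxylate | C[Si](C)(C)OC1=C[C@]2(C(=O)OCc3ccccc3)CC[C@H](O1)O2
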